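**Plan**

1. Cyclohexane numbering used here: C1 = C(OH)CH3, C2 = CH–aryl, C3 = CH2, C4 = CH–isopropenyl, C5 and C6 = CH2. The retrosynthesis cuts, in order: the two C–prenyl bonds at the quaternary carbon of the triketone ring, the aryl–isobutyryl bond, C4–C5 together with C6–C1, then C2–C3 and the aryl–CH2 bond.
2. Enabling feature: the unsubstituted C5–C6 bridge lies between a tertiary carbinol (C1, the trace of a methyl ketone) and a methine bearing CH2=C(CH3)– (C4, the trace of an SN2′ displacement on a 2-methylallyl chloride). An ethane-1,2-diyl dianion equivalent can therefore join a ketone and an allylic chloride.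
3. Forward: phloroglucinol → tris-MOM ether → arylacetic acid → enantioselective alkylation with a C5 bromo-chloride → methyl ketone 15.
4. Step 9 closes the cyclohexane ring: Cp2Zr(C2H4) inserts the ketone C=O (C6–C1), then copper-catalysed intramolecular SN2′ forms C4–C5 and the isopropenyl group.
5. The arene is then acylated by ortho-metalation and freed of MOM groups. The triketone ring arises last, by dearomative geminal diprenylation.
6. Stereochemistry: C2 by reagent control (chiral lithium amide alkylation); C1 relayed from C2 by Felkin–Anh addition; C4 relayed by a chair ring closure.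

Key step: step 9

Remark: the target is drawn as one enol tautomer of the 2-acylcyclohexane-1,3,5-trione core; the tautomers interconvert and the route delivers this equilibrium form.
Remark: the sense of induction of the chiral lithium amide in step 6 is checked by a test alkylation; the enantiomer of the base that furnishes 11 is the one used.

**Step 1**
Reactants: 1 2-methyl-2-vinyloxirane (racemic)
Product: 2 (2E)-4-bromo-2-methylbut-2-en-1-ol
Conditions: 48% aq. HBr, CuBr (5 mol%), Et2O, −20 → 0 °C
Reagents that add atoms: hydrogen bromide, Br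
Why: Copper-assisted SN2′ (conjugate) opening of the vinyl epoxide by bromide at the terminal vinyl carbon should give the primary allylic bromide and the (E)-trisubstituted alkene.

**Step 2**
Reactants: 2 (2E)-4-bromo-2-methylbut-2-en-1-ol
Product: 3 (2E)-4-bromo-1-chloro-2-methylbut-2-ene
Conditions: 1-chloro-N,N,2-trimethylprop-1-en-1-amine (1.1 equiv), CH2Cl2, 0 °C
Reagents that add atoms: 1-chloro-N,N,2-trimethylprop-1-en-1-amine, CC(C)=C(Cl)N(C)C
Why: Deoxychlorination of a primary allylic alcohol by an α-chloroenamine runs through an alkoxy-iminium chloride ion pair under neutral conditions, so the chloride should form without allylic transposition and without a free halide salt or phosphine that would attack the allylic bromide.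

**Step 3**
Reactants: 4 benzene-1,3,5-triol (phloroglucinol)
Product: 5 1,3,5-tris(methoxymethoxy)benzene
Conditions: NaH (3.6 equiv), MOMCl (3.6 equiv), DMF, 0 °C → rt
Reagents that add atoms: chloromethyl methyl ether, COCCl
Why: Threefold Williamson O-alkylation of the phloroglucinol trianion by the hard electrophile MOMCl should favour O- over C-alkylation and installs groups that direct the later metalations and can be removed without protic acid.

**Step 4**
Reactants: 5 1,3,5-tris(methoxymethoxy)benzene
Product: 7 2-[2,4,6-tris(methoxymethoxy)phenyl]ethan-1-ol, via aryllithium 6 (not isolated)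
Conditions: n-BuLi (1.1 equiv), THF, 0 °C, 1 h; ethylene oxide (3 equiv), 0 °C → rt; H2O
Reagents that add atoms: ethylene oxide, C1CO1
Why: Directed ortho-metalation at a ring CH flanked by two MOM ethers gives aryllithium 6, which opens ethylene oxide by SN2 attack.

**Step 5**
Reactants: 7 2-[2,4,6-tris(methoxymethoxy)phenyl]ethan-1-ol
Product: 9 [2,4,6-tris(methoxymethoxy)phenyl]acetic acid, via arylacetaldehyde 8 (not isolated)
Conditions: TEMPO (20 mol%), PhI(OAc)2 (2.2 equiv), MeCN/H2O 1:1, rt
Reagents that add atoms: water, O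
Why: Oxoammonium-catalysed (TEMPO) oxidation takes the primary alcohol through aldehyde 8 and its hydrate to the acid without a chlorine source that would attack the electron-rich ring and without cleaving the MOM ethers.

**Step 6**
Reactants: 9 [2,4,6-tris(methoxymethoxy)phenyl]acetic acid; 3 (2E)-4-bromo-1-chloro-2-methylbut-2-ene
Product: 11 (2R,4E)-6-chloro-5-methyl-2-[2,4,6-tris(methoxymethoxy)phenyl]hex-4-enoic acid, via dilithium enediolate 10 (not isolated)
Conditions: C2-symmetric N1,N3-bis[1-phenyl-2-(piperidin-1-yl)ethyl]propane-1,3-diamine (1.05 equiv; enantiomer giving the (R)-acid), n-BuLi (4.0 equiv), THF, 0 °C; 3 (1.2 equiv), −78 °C; cold 1 M HCl work-up (amine recovered)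
Reagents that add atoms: none
Why: Enantioselective alkylation of the arylacetic acid enediolate 10 inside a mixed aggregate with the C2-symmetric chiral dilithium amide sets the aryl-bearing stereocenter by reagent control, and the enediolate should attack only the more reactive, less hindered CH2Br end of 3 (SN2), which keeps the allylic chloride for step 9.

**Step 7**
Reactants: 11 (2R,4E)-6-chloro-5-methyl-2-[2,4,6-tris(methoxymethoxy)phenyl]hex-4-enoic acid
Product: 13 (2R,4E)-6-chloro-N-methoxy-N,5-dimethyl-2-[2,4,6-tris(methoxymethoxy)phenyl]hex-4-enamide, via acyl imidazole 12 (not isolated)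
Conditions: CDI (1.2 equiv), CH2Cl2, 0 °C; MeNH(OMe)·HCl (1.5 equiv), rt
Reagents that add atoms: N,O-dimethylhydroxylamine hydrochloride, CNOC.Cl
Why: Amide formation through the acyl imidazole (CDI activation) is mild and should not epimerise the α-aryl center, whose acidity is lowered because the di-ortho-substituted ring is twisted out of conjugation.

**Step 8**
Reactants: 13 (2R,4E)-6-chloro-N-methoxy-N,5-dimethyl-2-[2,4,6-tris(methoxymethoxy)phenyl]hex-4-enamide
Product: 15 (3R,5E)-7-chloro-6-methyl-3-[2,4,6-tris(methoxymethoxy)phenyl]hept-5-en-2-one, via bromomagnesium hemiaminal 14 (not isolated)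
Conditions: MeMgBr (1.5 equiv), THF, −78 → 0 °C; H2O
Reagents that add atoms: methylmagnesium bromide, C[Mg]Br
Why: Grignard addition to the N-methoxy-N-methylamide (Weinreb ketone synthesis) stops at the chelated hemiaminal 14 and gives the methyl ketone on work-up, the allylic chloride being inert to MeMgBr at low temperature without copper.

**Step 9**
Reactants: 15 (3R,5E)-7-chloro-6-methyl-3-[2,4,6-tris(methoxymethoxy)phenyl]hept-5-en-2-one
Product: 17 (1R,2R,4S)-1-methyl-2-[2,4,6-tris(methoxymethoxy)phenyl]-4-(prop-1-en-2-yl)cyclohexan-1-ol, via oxazirconacyclopentane 16 (not isolated)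
Conditions: Cp2ZrCl2 (1.2 equiv), EtMgBr (2.4 equiv), THF, −78 °C, 1 h; add 15, −78 → 0 °C; CuCl (10 mol%), 0 °C → rt; H2O
Reagents that add atoms: ethylmagnesium bromide, CC[Mg]Br
Why: Proposed new method: warming Cp2ZrEt2 (from Cp2ZrCl2 and EtMgBr) expels ethane and leaves Cp2Zr(C2H4), a zirconacyclopropane that acts as an ethane-1,2-diyl dianion; the ketone C=O of 15 inserts into one Zr–C bond to give oxazirconacyclopentane 16 (C6–C1 bond), and CuCl then transmetalates the remaining Zr–CH2 bond to an alkylcopper that attacks the alkene carbon of the allylic chloride in an intramolecular anti-SN2′ displacement (C4–C5 bond), which expels chloride and unveils the isopropenyl group. The closest known reaction types are the insertion of ketones into zirconocene–alkene complexes to give oxazirconacyclopentanes and the CuCl-catalysed allylation of zirconacycle Zr–C bonds by allylic chlorides, each known separately and intermolecularly but not joined into an annulation. The cyclohexane closes in a 6-exo-trig mode (attack on the proximal alkene carbon, new C=C exocyclic), the 8-membered alternative from attack at CH2Cl being out of reach. C1 is set in the insertion by Felkin–Anh control, the 2,4,6-trisubstituted aryl group on C2 standing perpendicular to the carbonyl and the C–C bond forming anti to it, which places the oxygen cis to the aryl group; C4 is set in the ring closure through a chair transition state that holds the aryl group and the developing isopropenyl group equatorial (2,4-cis). The step needs C=O insertion to outrun attack of the divalent zirconium on the allylic chloride and enolisation, which the poorly coordinating trisubstituted alkene, the low temperature and the exact 2:1 EtMgBr:Cp2ZrCl2 ratio (no free Grignard reagent) should secure, and it needs C2 to keep its configuration, which the absence of base and the non-conjugating aryl group favour.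

**Step 10**
Reactants: 17 (1R,2R,4S)-1-methyl-2-[2,4,6-tris(methoxymethoxy)phenyl]-4-(prop-1-en-2-yl)cyclohexan-1-ol
Product: 20 1-{3-[(1R,2R,5S)-2-hydroxy-2-methyl-5-(prop-1-en-2-yl)cyclohexyl]-2,4,6-tris(methoxymethoxy)phenyl}-2-methylpropan-1-one, via dilithio species 18 (not isolated), via lithium hemiaminal 19 (not isolated)
Conditions: n-BuLi (2.3 equiv), THF, −78 → 0 °C; N-methoxy-N,2-dimethylpropanamide (1.5 equiv), −78 °C → rt; H2O
Reagents that add atoms: N-methoxy-N,2-dimethylpropanamide, CON(C)C(=O)C(C)C
Why: After deprotonation of the carbinol, directed ortho-metalation at a ring CH between two MOM ethers and acylation of the aryllithium by the N-methoxy-N-methylamide give the aryl ketone without over-addition, and the two free ring positions are equivalent so one regioisomer results.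

**Step 11**
Reactants: 20 1-{3-[(1R,2R,5S)-2-hydroxy-2-methyl-5-(prop-1-en-2-yl)cyclohexyl]-2,4,6-tris(methoxymethoxy)phenyl}-2-methylpropan-1-one
Product: 22 1-{2,4,6-trihydroxy-3-[(1R,2R,5S)-2-hydroxy-2-methyl-5-(prop-1-en-2-yl)cyclohexyl]phenyl}-2-methylpropan-1-one, via tetrakis(trimethylsilyl) ether 21 (not isolated)
Conditions: TMSOTf (8 equiv), 2,2′-bipyridyl (12 equiv), MeCN, 0 °C → rt; H2O, rt
Reagents that add atoms: none
Why: Silyl triflate with 2,2′-bipyridyl cleaves aryl MOM ethers through pyridinium intermediates to aryl silyl ethers under buffered, non-protic conditions that should spare the tertiary carbinol (silylated in passing) and the isopropenyl group, and water then hydrolyses all Si–O bonds.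

**Step 12**
Reactants: 22 1-{2,4,6-trihydroxy-3-[(1R,2R,5S)-2-hydroxy-2-methyl-5-(prop-1-en-2-yl)cyclohexyl]phenyl}-2-methylpropan-1-one
Product: 24 3,5-dihydroxy-4-[(1R,2R,5S)-2-hydroxy-2-methyl-5-(prop-1-en-2-yl)cyclohexyl]-6,6-bis(3-methylbut-2-en-1-yl)-2-(2-methylpropanoyl)cyclohexa-2,4-dien-1-one (CNP0324849.1), via monoprenyl acylphloroglucinol 23 (not isolated)
Conditions: prenyl bromide (2.3 equiv), 10% aq. KOH, 0 °C → rt
Reagents that add atoms: 1-bromo-3-methylbut-2-ene, CC(C)=CCBr
Why: Twofold C-prenylation (SN2) of the acylphloroglucinol anion at the only unsubstituted ring carbon, the second alkylation being dearomative, should be preferred over attack at the ring carbon shielded by the cyclohexyl group and gives the geminal diprenyl triketone as its enol.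

**Compound list**

1 | 2-methyl-2-vinyloxirane (racemic) | C=CC1(C)CO1 | starting material
2 | (2E)-4-bromo-2-methylbut-2-en-1-ol | OC/C(C)=C/CBr | intermediate
3 | (2E)-4-bromo-1-chloro-2-methylbut-2-ene | ClC/C(C)=C/CBr | intermediate
4 | benzene-1,3,5-triol (phloroglucinol) | Oc1cc(O)cc(O)c1 | starting material
5 | 1,3,5-tris(methoxymethoxy)benzene | COCOc1cc(OCOC)cc(OCOC)c1 | intermediate
6 | [2,4,6-tris(methoxymethoxy)phenyl]lithium (formed in the flask) | [Li]c1c(OCOC)cc(OCOC)cc1OCOC | intermediate
7 | 2-[2,4,6-tris(methoxymethoxy)phenyl]ethan-1-ol | OCCc1c(OCOC)cc(OCOC)cc1OCOC | intermediate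
8 | [2,4,6-tris(methoxymethoxy)phenyl]acetaldehyde (formed in the flask) | O=CCc1c(OCOC)cc(OCOC)cc1OCOC | intermediate
9 | [2,4,6-tris(methoxymethoxy)phenyl]acetic acid | OC(=O)Cc1c(OCOC)cc(OCOC)cc1OCOC | intermediate
10 | dilithium 2-[2,4,6-tris(methoxymethoxy)phenyl]ethene-1,1-bis(olate) (formed in the flask) | [Li]OC(O[Li])=Cc1c(OCOC)cc(OCOC)cc1OCOC | intermediate
11 | (2R,4E)-6-chloro-5-methyl-2-[2,4,6-tris(methoxymethoxy)phenyl]hex-4-enoic acid | OC(=O)[C@@H](c1c(OCOC)cc(OCOC)cc1OCOC)C/C=C(\C)CCl | intermediate
12 | (2R,4E)-6-chloro-1-(imidazol-1-yl)-5-methyl-2-[2,4,6-tris(methoxymethoxy)phenyl]hex-4-en-1-one (formed in the flask) | O=C(n1ccnc1)[C@@H](c1c(OCOC)cc(OCOC)cc1OCOC)C/C=C(\C)CCl | intermediate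
13 | (2R,4E)-6-chloro-N-methoxy-N,5-dimethyl-2-[2,4,6-tris(methoxymethoxy)phenyl]hex-4-enamide | CON(C)C(=O)[C@@H](c1c(OCOC)cc(OCOC)cc1OCOC)C/C=C(\C)CCl | intermediate
14 | bromomagnesium alkoxide of the tetrahedral adduct of 13 and MeMgBr (formed in the flask) | CON(C)C(C)(O[Mg]Br)[C@@H](c1c(OCOC)cc(OCOC)cc1OCOC)C/C=C(\C)CCl | intermediate
15 | (3R,5E)-7-chloro-6-methyl-3-[2,4,6-tris(methoxymethoxy)phenyl]hept-5-en-2-one | CC(=O)[C@@H](c1c(OCOC)cc(OCOC)cc1OCOC)C/C=C(\C)CCl | intermediate
16 | 1,1-bis(cyclopentadienyl)-3-methyl-3-{(1R,3E)-5-chloro-4-methyl-1-[2,4,6-tris(methoxymethoxy)phenyl]pent-3-en-1-yl}-2-oxa-1-zirconacyclopentane, carbinol carbon configured as in 17 (formed in the flask) | C[C@]1(O[Zr](C2C=CC=C2)(C2C=CC=C2)CC1)[C@@H](c1c(OCOC)cc(OCOC)cc1OCOC)C/C=C(\C)CCl | intermediate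
17 | (1R,2R,4S)-1-methyl-2-[2,4,6-tris(methoxymethoxy)phenyl]-4-(prop-1-en-2-yl)cyclohexan-1-ol | C=C(C)[C@H]1CC[C@@](C)(O)[C@@H](c2c(OCOC)cc(OCOC)cc2OCOC)C1 | intermediate
18 | lithium alkoxide of 17 lithiated at the ring carbon between two MOM ethers (formed in the flask) | C=C(C)[C@H]1CC[C@@](C)(O[Li])[C@@H](c2c(OCOC)c([Li])c(OCOC)cc2OCOC)C1 | intermediate
19 | dilithium tetrahedral adduct of 18 and N-methoxy-N,2-dimethylpropanamide (formed in the flask) | C=C(C)[C@H]1CC[C@@](C)(O[Li])[C@@H](c2c(OCOC)c(C(O[Li])(N(C)OC)C(C)C)c(OCOC)cc2OCOC)C1 | intermediate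
20 | 1-{3-[(1R,2R,5S)-2-hydroxy-2-methyl-5-(prop-1-en-2-yl)cyclohexyl]-2,4,6-tris(methoxymethoxy)phenyl}-2-methylpropan-1-one | C=C(C)[C@H]1CC[C@@](C)(O)[C@@H](c2c(OCOC)c(C(=O)C(C)C)c(OCOC)cc2OCOC)C1 | intermediate
21 | tetrakis(trimethylsilyl) ether of 22, three aryl O–Si and the carbinol O–Si (formed in the flask) | C=C(C)[C@H]1CC[C@@](C)(O[Si](C)(C)C)[C@@H](c2c(O[Si](C)(C)C)c(C(=O)C(C)C)c(O[Si](C)(C)C)cc2O[Si](C)(C)C)C1 | intermediate
22 | 1-{2,4,6-trihydroxy-3-[(1R,2R,5S)-2-hydroxy-2-methyl-5-(prop-1-en-2-yl)cyclohexyl]phenyl}-2-methylpropan-1-one | C=C(C)[C@H]1CC[C@@](C)(O)[C@@H](c2c(O)c(C(=O)C(C)C)c(O)cc2O)C1 | intermediate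
23 | 1-{2,4,6-trihydroxy-3-[(1R,2R,5S)-2-hydroxy-2-methyl-5-(prop-1-en-2-yl)cyclohexyl]-5-(3-methylbut-2-en-1-yl)phenyl}-2-methylpropan-1-one (formed in the flask) | C=C(C)[C@H]1CC[C@@](C)(O)[C@@H](c2c(O)c(C(=O)C(C)C)c(O)c(CC=C(C)C)c2O)C1 | intermediate
24 | 3,5-dihydroxy-4-[(1R,2R,5S)-2-hydroxy-2-methyl-5-(prop-1-en-2-yl)cyclohexyl]-6,6-bis(3-methylbut-2-en-1-yl)-2-(2-methylpropanoyl)cyclohexa-2,4-dien-1-one (CNP0324849.1) | C=C(C)[C@H]1CC[C@@](C)(O)[C@@H](C2=C(O)C(CC=C(C)C)(CC=C(C)C)C(=O)C(C(=O)C(C)C)=C2O)C1 | target

**Step count and risks**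

Total step count: 12 (two steps for electrophile 3, ten in the main line).
Longest linear sequence: 10 steps (4 → 24, steps 3 to 12).

Steps most likely to fail:

1. Step 9 (Proposed new method). The divalent zirconium may attack the allylic chloride before the carbonyl inserts, facial selectivity in the insertion may be poor, or the alkylzirconium may be protonated without ring closure. The fallback sets out from 15 and returns at 17. Vinylmagnesium bromide (THF, −78 °C) adds to the ketone under the same Felkin–Anh control to give (3R,4R,6E)-8-chloro-3,7-dimethyl-4-[2,4,6-tris(methoxymethoxy)phenyl]octa-1,6-dien-3-ol F1. 9-BBN-H (THF, rt) hydroborates only the monosubstituted alkene to give 9-{(3R,4R,6E)-8-chloro-3-hydroxy-3,7-dimethyl-4-[2,4,6-tris(methoxymethoxy)phenyl]oct-6-en-1-yl}-9-borabicyclo[3.3.1]nonane F2, used without isolation. CuCl (10 mol%) and KOtBu (THF, rt → 40 °C) then effect the known copper-catalysed γ-selective allyl–alkyl coupling of an alkylborane with a primary allylic chloride, here intramolecular, which closes the ring to 17. The two bonds then form in separate, precedented events.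

2. Step 6. Enantioselectivity may be low or alkylation slow because both ortho positions of the aryl ring are substituted, and competing ring metalation may consume base. The fallback sets out from 9 and returns at 13, so it also replaces step 7. Pivaloyl chloride and Et3N (THF, −20 °C) convert 9 into 2,2-dimethylpropanoic [2,4,6-tris(methoxymethoxy)phenyl]acetic anhydride F3, used without isolation. This acylates lithiated (R)-4-benzyl-oxazolidin-2-one to give (4R)-4-benzyl-3-{[2,4,6-tris(methoxymethoxy)phenyl]acetyl}oxazolidin-2-one F4. NaN(SiMe3)2 (THF, −78 °C) forms the (Z)-sodium enolate of F4 F5, which 3 alkylates at its CH2Br end on the face away from the benzyl group to give (4R)-4-benzyl-3-{(2R,4E)-6-chloro-5-methyl-2-[2,4,6-tris(methoxymethoxy)phenyl]hex-4-enoyl}oxazolidin-2-one F6. AlMe3 with MeNH(OMe)·HCl (CH2Cl2, 0 °C) then exchanges the auxiliary for the N-methoxy-N-methylamide and returns 13.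

3. Step 12. O-alkylation, alkylation at the ring carbon that bears the cyclohexyl group, or incomplete second alkylation may compete. The fallback sets out from 22 and returns at 24. Pd(PPh3)4 (5 mol%) and 2-methylbut-3-en-2-yl methyl carbonate (2.5 equiv) in THF at rt deliver both prenyl groups by Tsuji–Trost allylation. The soft enol carbon attacks the unsubstituted terminus of the 1,1-dimethylallyl–palladium cation under near-neutral conditions, which should suppress O-alkylation. The sequence passes through 23 and makes no new compound.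

**Further compounds**

F1 | step 9 | (3R,4R,6E)-8-chloro-3,7-dimethyl-4-[2,4,6-tris(methoxymethoxy)phenyl]octa-1,6-dien-3-ol | C=C[C@@](C)(O)[C@@H](c1c(OCOC)cc(OCOC)cc1OCOC)C/C=C(\C)CCl
F2 | step 9 | 9-{(3R,4R,6E)-8-chloro-3-hydroxy-3,7-dimethyl-4-[2,4,6-tris(methoxymethoxy)phenyl]oct-6-en-1-yl}-9-borabicyclo[3.3.1]nonane | B1(CC[C@@](C)(O)[C@@H](c3c(OCOC)cc(OCOC)cc3OCOC)C/C=C(\C)CCl)C2CCCC1CCC2
F3 | step 6 | 2,2-dimethylpropanoic [2,4,6-tris(methoxymethoxy)phenyl]acetic anhydride | CC(C)(C)C(=O)OC(=O)Cc1c(OCOC)cc(OCOC)cc1OCOC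
F4 | step 6 | (4R)-4-benzyl-3-{[2,4,6-tris(methoxymethoxy)phenyl]acetyl}oxazolidin-2-one | O=C(Cc1c(OCOC)cc(OCOC)cc1OCOC)N1[C@H](Cc2ccccc2)COC1=O
F5 | step 6 | (Z)-sodium enolate of F4 | [Na]O/C(=C\c1c(OCOC)cc(OCOC)cc1OCOC)N1[C@H](Cc2ccccc2)COC1=O
F6 | step 6 | (4R)-4-benzyl-3-{(2R,4E)-6-chloro-5-methyl-2-[2,4,6-tris(methoxymethoxy)phenyl]hex-4-enoyl}oxazolidin-2-one | O=C([C@@H](c1c(OCOC)cc(OCOC)cc1OCOC)C/C=C(\C)CCl)N1[C@H](Cc2ccccc2)COC1=O
F0 | step 12 | none | none
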